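A direct plan would set the methine centre by rhodium-catalysed asymmetric 1,4-addition of an arylboronic acid to bromocoumarin A1, open the resulting chromanone A2, extend its chain to diazo enone A3, build the resorcinol ring from A3 and silyloxyacetylene A4 by photochemical Wolff/ketene–alkyne benzannulation, and end with Heck coupling and debenzylation. Its weakest steps would be the chain extension (ester half-reduction, then Wittig reaction), which would add length but no complexity; the diazo transfer, which would rely on clean kinetic enolisation of the enone methyl group; and the photochemical benzannulation, which would need the labile ynol ether A4 in excess and would pass through four unisolated ketene and cyclobutenone intermediates.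

The route rests on the phenolic oxygen at C2 of ring B (the central 2-hydroxy-3-methoxyphenyl ring): tied to the benzylic CH2 carbon, it turns the methine carbon, the CH2 carbon, C1 and C2 of ring B and this oxygen into a temporary 2,3-dihydrobenzofuran. The key step forms the methine–CH2 bond of that ring by enantioselective rhodium-carbene insertion of a diaryldiazomethane into the ArO–CH2–Ar group, so that three purchased arenes are united and the stereocentre is set in one operation; hydrogenolysis of the benzylic C–O bond then frees the phenol and the CH2 group. No ring is constructed, no chain is homologated, and no photochemistry or ynol ether is needed.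

Key step: step 6

Assumption: dirhodium tetrakis[(S)-(1-adamantyl)(N-phthalimido)acetate], Rh2(S-PTAD)4, is taken to give the (3S) series in step 6; if the sense of induction proved opposite, the equally available Rh2(R-PTAD)4 would be used with no other change.

Step 1
Reactants: 1 2,4-bis(benzyloxy)benzaldehyde
Product: 2 [2,4-bis(benzyloxy)phenyl]methanol
Conditions: NaBH4, THF/MeOH, 0 °C
Reagents that add atoms: none
Why: borohydride reduction of the aryl aldehyde to the benzylic alcohol, to which benzyl ethers are inert.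

Step 2
Reactants: 2 [2,4-bis(benzyloxy)phenyl]methanol; 3 5-bromo-2-hydroxy-3-methoxybenzaldehyde
Product: 4 2-{[2,4-bis(benzyloxy)phenyl]methoxy}-5-bromo-3-methoxybenzaldehyde
Conditions: PPh3, DIAD, THF, 0 → 25 °C
Reagents that add atoms: none
Why: Mitsunobu etherification, in which the acidic salicylaldehyde-type phenol of 3 displaces the alkoxyphosphonium derivative of the primary benzylic alcohol 2, so that the unstable 2,4-dialkoxybenzyl halide is avoided and the aldehyde and aryl bromide stay untouched.

Step 3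
Reactants: 4 2-{[2,4-bis(benzyloxy)phenyl]methoxy}-5-bromo-3-methoxybenzaldehyde; 5 1-(benzyloxy)-4-bromo-2-methoxybenzene
Product: 7 rac-(2-{[2,4-bis(benzyloxy)phenyl]methoxy}-5-bromo-3-methoxyphenyl)[4-(benzyloxy)-3-methoxyphenyl]methanol, via arylmagnesium bromide 6 (not isolated)
Conditions: 5, Mg, THF, 40 °C; then 4, THF, −20 → 0 °C; then H2O
Reagents that add atoms: none
Why: Grignard addition to the aldehyde, in which the arylmagnesium bromide adds to the formyl group faster than it could exchange with the aryl bromide of 4, and the carbinol centre needs no control because step 4 removes it.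

Step 4
Reactants: 7 rac-(2-{[2,4-bis(benzyloxy)phenyl]methoxy}-5-bromo-3-methoxyphenyl)[4-(benzyloxy)-3-methoxyphenyl]methanol
Product: 8 (2-{[2,4-bis(benzyloxy)phenyl]methoxy}-5-bromo-3-methoxyphenyl)[4-(benzyloxy)-3-methoxyphenyl]methanone
Conditions: MnO2 (activated), CH2Cl2, 25 °C
Reagents that add atoms: none
Why: oxidation of the doubly benzylic alcohol with activated manganese dioxide, a reagent selective for benzylic alcohols that leaves the benzylic ethers and the bromide alone.

Step 5
Reactants: 8 (2-{[2,4-bis(benzyloxy)phenyl]methoxy}-5-bromo-3-methoxyphenyl)[4-(benzyloxy)-3-methoxyphenyl]methanone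
Product: 9 [(2-{[2,4-bis(benzyloxy)phenyl]methoxy}-5-bromo-3-methoxyphenyl)[4-(benzyloxy)-3-methoxyphenyl]methylidene]hydrazine (E/Z mixture)
Conditions: N2H4·H2O (10 equiv), AcOH (cat.), EtOH, 80 °C
Reagents that add atoms: hydrazine NN
Why: acid-catalysed hydrazone formation from the diaryl ketone with excess hydrazine (which suppresses the azine); both C=N isomers lead to the same diazo compound, so the geometry is immaterial.

Step 6
Reactants: 9 [(2-{[2,4-bis(benzyloxy)phenyl]methoxy}-5-bromo-3-methoxyphenyl)[4-(benzyloxy)-3-methoxyphenyl]methylidene]hydrazine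
Product: 11 (2R,3S)-2-[2,4-bis(benzyloxy)phenyl]-3-[4-(benzyloxy)-3-methoxyphenyl]-5-bromo-7-methoxy-2,3-dihydro-1-benzofuran, via diaryldiazomethane 10 (not isolated)
Conditions: MnO2 (activated), MgSO4, CH2Cl2, 0 °C, filtration; then Rh2(S-PTAD)4 (1 mol %), CH2Cl2, 0 → 25 °C
Reagents that add atoms: none
Why: Manganese dioxide dehydrogenates the hydrazone to diaryldiazomethane 10, which loses N2 at the dirhodium tetracarboxylate to give a donor/donor rhodium carbene that inserts, through an asynchronous hydride-transfer-like three-centre transition state, into one of the two enantiotopic C–H bonds of the ArO–CH2–Ar group. The closest known reaction type is the enantioselective intramolecular C–H insertion of diaryl rhodium carbenes derived from 2-benzyloxybenzophenone hydrazones, which gives 2,3-diaryl-2,3-dihydrobenzofurans. The only ring closed is the five-membered O-heterocycle, by 1,5-C–H insertion that forms the C2–C3 bond, and this ring is temporary. C3, the future methine stereocentre, is set by the carbene face that the chiral phthalimido-adamantylacetate ligand sphere leaves open, and C2 by the choice between the two benzylic hydrogens (cis isomer expected); C2 is erased in step 8, so only C3 matters. The step needs chemoselectivity for 1,5-insertion over azine formation, Buchner addition to the benzyl rings and insertion into OCH3 or OCH2Ph groups, and the substrate secures it because the C–H bond attacked is benzylic, α to oxygen, activated by the 2,4-dialkoxyaryl group and the only one that can reach the carbene through a five-membered transition state, while slow delivery of the diazo solution limits azine formation.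

Step 7
Reactants: 11 (2R,3S)-2-[2,4-bis(benzyloxy)phenyl]-3-[4-(benzyloxy)-3-methoxyphenyl]-5-bromo-7-methoxy-2,3-dihydro-1-benzofuran
Product: 12 2-[(2R,3S)-2-[2,4-bis(benzyloxy)phenyl]-3-[4-(benzyloxy)-3-methoxyphenyl]-7-methoxy-2,3-dihydro-1-benzofuran-5-yl]-4,4,5,5-tetramethyl-1,3,2-dioxaborolane
Conditions: B2pin2, PdCl2(dppf) (3 mol %), KOAc, dioxane, 85 °C
Reagents that add atoms: bis(pinacolato)diboron CC1(C)OB(B2OC(C)(C)C(C)(C)O2)OC1(C)C
Why: Miyaura borylation of the aryl bromide (oxidative addition to zerovalent palladium, acetate-assisted transmetallation), which exchanges the one group that hydrogenolysis would remove for a boronate that survives it; potassium acetate is too weak a base to affect C2–H or C3–H.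

Step 8
Reactants: 12 2-[(2R,3S)-2-[2,4-bis(benzyloxy)phenyl]-3-[4-(benzyloxy)-3-methoxyphenyl]-7-methoxy-2,3-dihydro-1-benzofuran-5-yl]-4,4,5,5-tetramethyl-1,3,2-dioxaborolane
Product: 13 4-[(2S)-2-(4-hydroxy-3-methoxyphenyl)-2-[2-hydroxy-3-methoxy-5-(4,4,5,5-tetramethyl-1,3,2-dioxaborolan-2-yl)phenyl]ethyl]benzene-1,3-diol
Conditions: H2 (3 atm), Pd(OH)2/C, THF/EtOH, 25 → 45 °C
Reagents that add atoms: none
Why: catalytic hydrogenolysis, which cleaves the three benzyl ethers and the benzylic C2–O bond of the dihydrobenzofuran (by then that of an ortho,para-dihydroxybenzyl aryl ether, as in the known opening of pterocarpans to 2′-hydroxyisoflavans), so that C2 becomes the CH2 group and the ring B phenol is freed, while C3 (no leaving group, no acid present) keeps its configuration and the pinacol boronate is not reduced.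

Step 9
Reactants: 14 3,5-dihydroxybenzaldehyde
Product: 15 5-formyl-1,3-phenylene diacetate
Conditions: Ac2O, pyridine, DMAP (cat.), CH2Cl2, 0 → 25 °C
Reagents that add atoms: acetic anhydride CC(=O)OC(C)=O
Why: DMAP-catalysed O-acetylation of both phenols, which masks them during the chromium-mediated step and allows their release in the final flask.

Step 10
Reactants: 15 5-formyl-1,3-phenylene diacetate
Product: 16 5-[(E)-2-iodoethenyl]-1,3-phenylene diacetate
Conditions: CHI3, CrCl2, THF, 0 °C
Reagents that add atoms: iodoform IC(I)I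
Why: Takai olefination, in which the geminal dichromium species formed from iodoform and divalent chromium adds to the aldehyde and eliminates to the (E)-vinyl iodide, the isomer favoured for aryl aldehydes; aryl acetates are inert to the reagent.

Step 11
Reactants: 13 4-[(2S)-2-(4-hydroxy-3-methoxyphenyl)-2-[2-hydroxy-3-methoxy-5-(4,4,5,5-tetramethyl-1,3,2-dioxaborolan-2-yl)phenyl]ethyl]benzene-1,3-diol; 16 5-[(E)-2-iodoethenyl]-1,3-phenylene diacetate
Product: 18 4-[(2S)-2-{5-[(E)-2-(3,5-dihydroxyphenyl)ethenyl]-2-hydroxy-3-methoxyphenyl}-2-(4-hydroxy-3-methoxyphenyl)ethyl]benzene-1,3-diol (CNP0254096.1), via stilbene diacetate 17 (not isolated)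
Conditions: Pd(PPh3)4 (5 mol %), K3PO4, degassed THF/H2O, 45 °C; then K2CO3, MeOH, 25 °C; aq. NH4Cl
Reagents that add atoms: none
Why: Suzuki–Miyaura coupling of the aryl pinacol boronate with the (E)-vinyl iodide, which retains the alkene geometry and tolerates free phenols, followed in the same flask by carbonate-mediated methanolysis of the two aryl acetates; neither operation touches the diarylmethine centre.

**Compound list**
1 | 2,4-bis(benzyloxy)benzaldehyde | O=Cc1ccc(OCc2ccccc2)cc1OCc1ccccc1 | starting material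
2 | [2,4-bis(benzyloxy)phenyl]methanol | OCc1ccc(OCc2ccccc2)cc1OCc1ccccc1 | intermediate
3 | 5-bromo-2-hydroxy-3-methoxybenzaldehyde | COc1cc(Br)cc(C=O)c1O | starting material
4 | 2-{[2,4-bis(benzyloxy)phenyl]methoxy}-5-bromo-3-methoxybenzaldehyde | COc1cc(Br)cc(C=O)c1OCc1ccc(OCc2ccccc2)cc1OCc1ccccc1 | intermediate
5 | 1-(benzyloxy)-4-bromo-2-methoxybenzene | COc1cc(Br)ccc1OCc1ccccc1 | starting material
6 | [4-(benzyloxy)-3-methoxyphenyl]magnesium bromide | COc1cc([Mg]Br)ccc1OCc1ccccc1 | intermediate (not isolated)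
7 | rac-(2-{[2,4-bis(benzyloxy)phenyl]methoxy}-5-bromo-3-methoxyphenyl)[4-(benzyloxy)-3-methoxyphenyl]methanol | COc1cc(C(O)c2cc(Br)cc(OC)c2OCc2ccc(OCc3ccccc3)cc2OCc2ccccc2)ccc1OCc1ccccc1 | intermediate
8 | (2-{[2,4-bis(benzyloxy)phenyl]methoxy}-5-bromo-3-methoxyphenyl)[4-(benzyloxy)-3-methoxyphenyl]methanone | COc1cc(C(=O)c2cc(Br)cc(OC)c2OCc2ccc(OCc3ccccc3)cc2OCc2ccccc2)ccc1OCc1ccccc1 | intermediate
9 | [(2-{[2,4-bis(benzyloxy)phenyl]methoxy}-5-bromo-3-methoxyphenyl)[4-(benzyloxy)-3-methoxyphenyl]methylidene]hydrazine (E/Z mixture) | COc1cc(C(=NN)c2cc(Br)cc(OC)c2OCc2ccc(OCc3ccccc3)cc2OCc2ccccc2)ccc1OCc1ccccc1 | intermediate (key-step precursor)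
10 | 2-{[2,4-bis(benzyloxy)phenyl]methoxy}-1-{[4-(benzyloxy)-3-methoxyphenyl](diazo)methyl}-5-bromo-3-methoxybenzene | COc1cc(C(=[N+]=[N-])c2cc(Br)cc(OC)c2OCc2ccc(OCc3ccccc3)cc2OCc2ccccc2)ccc1OCc1ccccc1 | intermediate (not isolated)
11 | (2R,3S)-2-[2,4-bis(benzyloxy)phenyl]-3-[4-(benzyloxy)-3-methoxyphenyl]-5-bromo-7-methoxy-2,3-dihydro-1-benzofuran (2,3-cis) | COc1cc(Br)cc2c1O[C@@H](c1ccc(OCc3ccccc3)cc1OCc1ccccc1)[C@H]2c1ccc(OCc2ccccc2)c(OC)c1 | intermediate (key-step product)
12 | 2-[(2R,3S)-2-[2,4-bis(benzyloxy)phenyl]-3-[4-(benzyloxy)-3-methoxyphenyl]-7-methoxy-2,3-dihydro-1-benzofuran-5-yl]-4,4,5,5-tetramethyl-1,3,2-dioxaborolane | COc1cc(B3OC(C)(C)C(C)(C)O3)cc2c1O[C@@H](c1ccc(OCc3ccccc3)cc1OCc1ccccc1)[C@H]2c1ccc(OCc2ccccc2)c(OC)c1 | intermediate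
13 | 4-[(2S)-2-(4-hydroxy-3-methoxyphenyl)-2-[2-hydroxy-3-methoxy-5-(4,4,5,5-tetramethyl-1,3,2-dioxaborolan-2-yl)phenyl]ethyl]benzene-1,3-diol | COc1cc([C@H](Cc2ccc(O)cc2O)c2cc(B3OC(C)(C)C(C)(C)O3)cc(OC)c2O)ccc1O | intermediate
14 | 3,5-dihydroxybenzaldehyde | O=Cc1cc(O)cc(O)c1 | starting material
15 | 5-formyl-1,3-phenylene diacetate | CC(=O)Oc1cc(C=O)cc(OC(C)=O)c1 | intermediate
16 | 5-[(E)-2-iodoethenyl]-1,3-phenylene diacetate | CC(=O)Oc1cc(/C=C/I)cc(OC(C)=O)c1 | intermediate
17 | 5-[(E)-2-{3-[(1S)-2-(2,4-dihydroxyphenyl)-1-(4-hydroxy-3-methoxyphenyl)ethyl]-4-hydroxy-5-methoxyphenyl}ethenyl]-1,3-phenylene diacetate | COc1cc([C@H](Cc2ccc(O)cc2O)c2cc(/C=C/c3cc(OC(C)=O)cc(OC(C)=O)c3)cc(OC)c2O)ccc1O | intermediate (not isolated)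
18 | 4-[(2S)-2-{5-[(E)-2-(3,5-dihydroxyphenyl)ethenyl]-2-hydroxy-3-methoxyphenyl}-2-(4-hydroxy-3-methoxyphenyl)ethyl]benzene-1,3-diol (CNP0254096.1) | COc1cc([C@H](Cc2ccc(O)cc2O)c2cc(/C=C/c3cc(O)cc(O)c3)cc(OC)c2O)ccc1O | target

Total step count: 11. Longest linear sequence: 9 steps (steps 1 to 8 and step 11, from 1 to 18); steps 9 and 10 form the side branch to 16.

**Steps most likely to fail**

Step 6 (carbene C–H insertion). What may go wrong: self-coupling of the electron-rich diazo compound to the azine before it reaches the catalyst, or weak facial discrimination at the carbene because of the flanking 7-methoxy group. Fallback: setting out from ketone 8, the same C2–C3 bond would be made by an anionic route. Benzylic deprotonation of the ArO–CH2–Ar group (KOt-Bu, DMF, 60 °C), addition of the anion to the ketone and acid-catalysed dehydration (p-TsOH, toluene) would give 2-[2,4-bis(benzyloxy)phenyl]-3-[4-(benzyloxy)-3-methoxyphenyl]-5-bromo-7-methoxy-1-benzofuran F1. Asymmetric cis-hydrogenation of its C2=C3 bond with a chiral ruthenium bis(N-heterocyclic carbene) catalyst (Ru(cod)(2-methylallyl)2, SINpEt·HBF4, KOt-Bu, H2; ligand enantiomer chosen for 3S) would come back to the route at 11. This hydrogenation of a tetrasubstituted alkene is itself demanding.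

Step 8 (hydrogenolysis). What may go wrong: the cyclic benzylic C–O bond may survive after the benzyl ethers have been cleaved, and forcing it with acid would risk ionisation at C2 and loss of the C3 configuration through a triarylethene. Fallback: setting out from 12, mild hydrogenolysis (H2, 1 atm, Pd/C, EtOAc, 25 °C) would be stopped at 4-[(2R,3S)-3-(4-hydroxy-3-methoxyphenyl)-7-methoxy-5-(4,4,5,5-tetramethyl-1,3,2-dioxaborolan-2-yl)-2,3-dihydro-1-benzofuran-2-yl]benzene-1,3-diol F2. The ring would then be opened by an ionic route: under K2CO3 in THF/MeOH the para-phenoxide of the 2,4-dihydroxyphenyl group expels the ring B phenoxide (retro-oxa-Michael), and NaBH4 present in the flask reduces the para-quinone methide at its exocyclic carbon, which comes back to the route at 13.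

Step 11 (coupling on the unprotected tetraphenol). What may go wrong: oxidative degradation of the polyphenolate and protodeboronation of the para-hydroxyaryl boronate under aqueous base. Fallback: setting out from 13, the four phenols would be acetylated (Ac2O, pyridine, DMAP) to 4-[(2S)-2-[4-(acetyloxy)-3-methoxyphenyl]-2-[2-(acetyloxy)-3-methoxy-5-(4,4,5,5-tetramethyl-1,3,2-dioxaborolan-2-yl)phenyl]ethyl]-1,3-phenylene diacetate F3. F3 would be coupled with 16 under anhydrous fluoride conditions (Pd(PPh3)4, CsF, THF, 60 °C) to the hexaacetate 5-[(E)-2-{4-(acetyloxy)-3-[(1S)-1-[4-(acetyloxy)-3-methoxyphenyl]-2-[2,4-bis(acetyloxy)phenyl]ethyl]-5-methoxyphenyl}ethenyl]-1,3-phenylene diacetate F4. Methanolysis of all six acetates (K2CO3, MeOH, 0 °C) would come back to the route at 18.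

**Further compounds**
F1 | step 6 | 2-[2,4-bis(benzyloxy)phenyl]-3-[4-(benzyloxy)-3-methoxyphenyl]-5-bromo-7-methoxy-1-benzofuran | COc1cc(Br)cc2c(-c3ccc(OCc4ccccc4)c(OC)c3)c(-c3ccc(OCc4ccccc4)cc3OCc3ccccc3)oc12
F2 | step 8 | 4-[(2R,3S)-3-(4-hydroxy-3-methoxyphenyl)-7-methoxy-5-(4,4,5,5-tetramethyl-1,3,2-dioxaborolan-2-yl)-2,3-dihydro-1-benzofuran-2-yl]benzene-1,3-diol | COc1cc(B3OC(C)(C)C(C)(C)O3)cc2c1O[C@@H](c1ccc(O)cc1O)[C@H]2c1ccc(O)c(OC)c1
F3 | step 11 | 4-[(2S)-2-[4-(acetyloxy)-3-methoxyphenyl]-2-[2-(acetyloxy)-3-methoxy-5-(4,4,5,5-tetramethyl-1,3,2-dioxaborolan-2-yl)phenyl]ethyl]-1,3-phenylene diacetate | COc1cc([C@H](Cc2ccc(OC(C)=O)cc2OC(C)=O)c2cc(B3OC(C)(C)C(C)(C)O3)cc(OC)c2OC(C)=O)ccc1OC(C)=O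
F4 | step 11 | 5-[(E)-2-{4-(acetyloxy)-3-[(1S)-1-[4-(acetyloxy)-3-methoxyphenyl]-2-[2,4-bis(acetyloxy)phenyl]ethyl]-5-methoxyphenyl}ethenyl]-1,3-phenylene diacetate | COc1cc([C@H](Cc2ccc(OC(C)=O)cc2OC(C)=O)c2cc(/C=C/c3cc(OC(C)=O)cc(OC(C)=O)c3)cc(OC)c2OC(C)=O)ccc1OC(C)=O
A1 | direct plan | 6-bromo-8-methoxy-2H-chromen-2-one | COc1cc(Br)cc2ccc(=O)oc12
A2 | direct plan | (4S)-4-[4-(benzyloxy)-3-methoxyphenyl]-6-bromo-8-methoxychroman-2-one | COc1cc([C@@H]2CC(=O)Oc3c(OC)cc(Br)cc32)ccc1OCc1ccccc1
A3 | direct plan | (3E,6S)-6-[4-(benzyloxy)-3-methoxyphenyl]-6-[2-(benzyloxy)-5-bromo-3-methoxyphenyl]-1-diazohex-3-en-2-one | COc1cc([C@H](C/C=C/C(=O)C=[N+]=[N-])c2cc(Br)cc(OC)c2OCc2ccccc2)ccc1OCc1ccccc1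
A4 | direct plan | triisopropylsilyloxyacetylene | C#CO[Si](C(C)C)(C(C)C)C(C)C
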